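**Plan**

1. Retrosynthetic cuts, in order: ring B of the labdane half at C9–C10 (exocyclic C8=C17 from an allylsilane); then the C9–C11 bond; then the two [5+2] bonds C15–C8′ and C14–C13′; then the ring contraction and bicyclisation of an abietane.
2. Forward: rings A′/B′/C′ by enantioselective polyene cyclisation, Wolff contraction to the 6-5-6 hydroxy-p-quinone, [5+2] with a dienyl acetate to the bicyclo[3.2.1]octane; ring A made separately and joined by allyl–alkenyl Suzuki coupling; ring B closed last.
3. Enabling feature: ring B carries the C8=C17 methylene next to C9–H and the quaternary C10–CH3, the retron of a tertiary C10 cation (from a C10=C20 methylene) captured at C9 by a (Z)-allylsilane C9=C8–C17–Si.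
4. Stereochemistry: C5′/C10′ from the chiral acid in the bicyclisation; C6′ thermodynamic; C8′, C13′, C14 from the [5+2] (α face, endo); C4 from Cu-catalysed asymmetric conjugate addition; C5 from trans enolate allylation; C9 and C10 from the chair transition state of the key step.
5. Alkene geometry: C12=C13 (E) comes from the diene, C8=C9 (Z) from syn borylcupration; the methyl ester and enol acetate are removed in the last step.

Key step: step 21

Remark on numbering: the south half is numbered as a labdane (ring A = C1–C5, C10; ring B = C5–C10; C17 = exocyclic CH2, C20 = C10 methyl); the north half as an abietane with primes (C8′–C14′ = former quinone ring, C7′ = formyl carbon on C6′); the diene carbons become C11–C16.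

Assumption: 2-isopropylanisole, geranyl chloride, (E)-3-methylpent-2-en-4-yn-1-ol and methyl 3-oxocyclohex-1-ene-1-carboxylate are taken as purchasable. Chiral catalysts are used in the enantiomeric form that gives the configurations drawn.

Step 1
Reactants: 1 2-isopropylanisole
Product: 2 4-(chloromethyl)-1-methoxy-2-(propan-2-yl)benzene
Conditions: (CH2O)n, HCl (g), ZnCl2 (cat.), AcOH, 50 °C
Reagents that add atoms: formaldehyde (C=O); hydrogen chloride (Cl)
Why: Blanc chloromethylation, an electrophilic aromatic substitution directed para to the methoxy group (the other activated position lies next to the isopropyl group); no stereocentre is formed.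

Step 2
Reactants: 2 4-(chloromethyl)-1-methoxy-2-(propan-2-yl)benzene; 3 geranyl chloride
Product: 5 4-[(3E)-4,8-dimethylnona-3,7-dien-1-yl]-1-methoxy-2-(propan-2-yl)benzene, via benzylmagnesium chloride 4 (not isolated)
Conditions: Mg, THF, 0 °C; then 3, Li2CuCl4 (cat.), THF, −10 °C
Reagents that add atoms: none
Why: Copper-catalysed SN2 coupling of a benzylic Grignard reagent with a primary allylic chloride at its unsubstituted terminus, which keeps the E geometry of the geranyl unit.

Step 3
Reactants: 5 homogeranylarene
Product: 6 (+)-ferruginol methyl ether, (4bS,8aS)-3-methoxy-4b,8,8-trimethyl-2-(propan-2-yl)-4b,5,6,7,8,8a,9,10-octahydrophenanthrene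
Conditions: SbCl5·(R)-3,3′-dichloro-BINOL (1:1 complex), CH2Cl2, −78 °C
Reagents that add atoms: none
Why: Enantioselective proton-initiated cation–olefin bicyclisation with Friedel–Crafts termination para to the isopropyl group: the SbCl5-activated chiral BINOL proton adds to one face of the terminal alkene, and chair–chair anti additions across the E alkene set the trans ring fusion (H5′ α, C10′ methyl β).

Step 4
Reactants: 6 (+)-ferruginol methyl ether
Product: 7 sugiol methyl ether (12-methoxyabieta-8,11,13-trien-7-one)
Conditions: CrO3, AcOH–Ac2O, 0 °C → rt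
Reagents that add atoms: chromium trioxide (O=[Cr](=O)=O)
Why: Benzylic oxidation of the ring methylene C7′ para to the methoxy group, the known oxidation pattern of ferruginol and dehydroabietate derivatives; the stereocentres are untouched.

Step 5
Reactants: 7 sugiol methyl ether
Product: 9 6-diazo-12-methoxyabieta-8,11,13-trien-7-one, via trifluoroacetyl ketone 8 (not isolated)
Conditions: LiHMDS, THF, −78 °C; CF3CO2CH2CF3; then MsN3, Et3N, MeCN–H2O, rt
Reagents that add atoms: methanesulfonyl azide (CS(=O)(=O)N=[N+]=[N-])
Why: Detrifluoroacetylative Regitz-type diazo transfer: C6′ is the only enolisable position of the aryl ketone, is trifluoroacetylated and then exchanges the acyl group for N2.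

Step 6
Reactants: 9 6-diazo-12-methoxyabieta-8,11,13-trien-7-one
Product: 12 methyl (4aS,9R,9aS)-6-methoxy-1,1,4a-trimethyl-7-(propan-2-yl)-2,3,4,4a,9,9a-hexahydro-1H-fluorene-9-carboxylate, via ring-contracted ketene 10 (not isolated), via C6-epimeric ester mixture 11 (not isolated)
Conditions: hν (medium-pressure Hg lamp, Pyrex), MeOH, 0 °C; then NaOMe (cat.), MeOH, 50 °C
Reagents that add atoms: methanol (CO)
Why: Photochemical Wolff rearrangement in which aryl carbon C8′ migrates from C7′ to the carbene carbon C6′; methanol traps the ring-contracted ketene, and methoxide equilibration puts the ester on the less hindered α face (trans to C4′ and to the C10′ methyl), which sets C6′.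

Step 7
Reactants: 12 ring-contracted methyl ester
Product: 13 methyl (4aS,9R,9aS)-6-hydroxy-1,1,4a-trimethyl-7-(propan-2-yl)-2,3,4,4a,9,9a-hexahydro-1H-fluorene-9-carboxylate
Conditions: BBr3, CH2Cl2, −78 → −20 °C
Reagents that add atoms: none
Why: Lewis-acid cleavage of the aryl methyl ether by BBr3, which at low temperature is faster than cleavage of the hindered methyl ester.

Step 8
Reactants: 13 phenol ester
Product: 14 (4aS,9R,9aS)-9-(hydroxymethyl)-1,1,4a-trimethyl-7-(propan-2-yl)-2,3,4,4a,9,9a-hexahydro-1H-fluoren-6-ol
Conditions: LiAlH4, THF, 0 °C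
Reagents that add atoms: none
Why: Hydride reduction of the ester to the primary alcohol; no stereocentre is touched.

Step 9
Reactants: 14 phenol alcohol
Product: 17 (4aS,9R,9aS)-6-hydroxy-1,1,4a-trimethyl-5,8-dioxo-7-(propan-2-yl)-2,3,4,4a,5,8,9,9a-octahydro-1H-fluorene-9-carbaldehyde, via o-quinone aldehyde 15 (not isolated), via arylthio-o-quinone 16 (not isolated)
Conditions: IBX (excess), DMSO, rt; then C6F5SH; then NaOH, MeOH, air; H3O+
Reagents that add atoms: IBX (O=C1OI(=O)(O)c2ccccc12); sodium hydroxide ([Na+].[OH-])
Why: IBX oxidises the primary alcohol to the aldehyde and the phenol at its free ortho position C11′ to the o-quinone; thiol conjugate addition at C14′, reoxidation and addition–elimination by hydroxide then give the 12-hydroxy-11,14-quinone, a sequence known on this ring pattern, and the base leaves C6′ in its thermodynamic α configuration.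

Step 10
Reactants: 18 (E)-3-methylpent-2-en-4-yn-1-ol
Product: 19 (E)-3-methylpenta-2,4-dien-1-ol
Conditions: H2 (1 atm), Lindlar catalyst (Pd/CaCO3, Pb(OAc)2-poisoned), quinoline, EtOAc, 0 °C
Reagents that add atoms: none
Why: Lindlar semihydrogenation of the terminal alkyne to the vinyl group; the E trisubstituted alkene is not touched.

Step 11
Reactants: 19 (E)-3-methylpenta-2,4-dien-1-ol
Product: 20 (E)-3-methylpenta-2,4-dien-1-yl acetate
Conditions: Ac2O, pyridine, DMAP (cat.), CH2Cl2, 0 °C
Reagents that add atoms: acetic anhydride (CC(=O)OC(C)=O)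
Why: Acylation of the primary allylic alcohol gives the handle that later serves as the allylic leaving group.

Step 12
Reactants: 17 hydroxyquinone aldehyde; 20 dienyl acetate
Product: 21 [5+2] adduct: bicyclo[3.2.1]oct-3-ene-2,8-dione (C14′=O bridge, C12′=O, C11′–OH enol) fused to the trans-hydrindane, with C15 on C8′ (α face) and the (E)-4-acetoxybut-2-en-2-yl group on C14 syn to the three-carbon bridge
Conditions: BF3·OEt2, CH2Cl2, −78 → −40 °C
Reagents that add atoms: none
Why: Perezone-type cationic [5+2] cycloaddition: BF3 chelated between O11′ and O12′ makes C8′–C9′–C11′–C12′–C13′ a 2-oxidopentadienyl cation, the unsubstituted diene terminus C15 bonds to C8′ and C13′ closes onto the allyl cation at C14; approach anti to the angular C10′ methyl sets C8′ and C13′, the endo arrangement with the C12=C13 unit under the C9′–C11′–C12′ bridge sets C14, and the E alkene is retained.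

Step 13
Reactants: 22 methyl 3-oxocyclohex-1-ene-1-carboxylate
Product: 24 methyl (1R,2S)-1-methyl-3-oxo-2-(prop-2-en-1-yl)cyclohexane-1-carboxylate, via zinc enolate 23 (not isolated)
Conditions: Me2Zn, Cu(OTf)2·C6H6 (cat.), chiral sulfonate-bearing N-heterocyclic carbene silver complex [Ag(L*)]2 (cat.), t-BuOMe, −30 °C; then allyl acetate, Pd(PPh3)4 (cat.), 0 °C
Reagents that add atoms: dimethylzinc (C[Zn]C); allyl acetate (C=CCOC(C)=O)
Why: Copper-catalysed asymmetric conjugate addition of Me2Zn to the γ-keto ester sets the R quaternary centre C4 under ligand control, and Tsuji–Trost allylation of the regiodefined zinc enolate brings the allyl group in axially, anti to the pseudoaxial ester (trans to CO2Me, cis to CH3), which sets C5.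

Step 14
Reactants: 24 allyl ketone
Product: 25 methyl (1R,2R)-1-methyl-3-methylidene-2-(prop-2-en-1-yl)cyclohexane-1-carboxylate
Conditions: Zn, CH2Br2, TiCl4, THF–CH2Cl2, 0 °C → rt
Reagents that add atoms: dibromomethane (BrCBr)
Why: Lombardo methylenation, a non-basic carbonyl olefination that does not epimerise the kinetically set C5 and leaves the ester alone.

Step 15
Reactants: 25 methylene diene
Product: 27 methyl (1R,2R)-2-(3-hydroxypropyl)-1-methyl-3-methylidenecyclohexane-1-carboxylate, via trialkylborane 26 (not isolated)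
Conditions: Sia2BH, THF, −20 → 0 °C; then H2O2, pH 7 buffer, MeOH
Reagents that add atoms: hydrogen peroxide (OO)
Why: Anti-Markovnikov hydroboration with the bulky disiamylborane, which should prefer the monosubstituted allyl alkene over the hindered 1,1-disubstituted one, followed by oxidation with retention.

Step 16
Reactants: 27 primary alcohol
Product: 28 methyl (1R,2R)-1-methyl-3-methylidene-2-(3-oxopropyl)cyclohexane-1-carboxylate
Conditions: Dess–Martin periodinane, NaHCO3, CH2Cl2, rt
Reagents that add atoms: none
Why: Dess–Martin oxidation of the primary alcohol to the aldehyde under neutral conditions.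

Step 17
Reactants: 28 aldehyde
Product: 29 methyl (1R,2R)-2-(but-3-yn-1-yl)-1-methyl-3-methylidenecyclohexane-1-carboxylate
Conditions: Ohira–Bestmann reagent, K2CO3, MeOH, 0 °C → rt
Reagents that add atoms: dimethyl (1-diazo-2-oxopropyl)phosphonate (CC(=O)C(=[N+]=[N-])P(=O)(OC)OC)
Why: Seyferth–Gilbert homologation with the Ohira–Bestmann reagent converts the aldehyde into the terminal alkyne C8≡C9 under mild base that the hindered ester tolerates.

Step 18
Reactants: 29 terminal alkyne
Product: 30 methyl (1R,2R)-1-methyl-3-methylidene-2-[(3Z)-4-(4,4,5,5-tetramethyl-1,3,2-dioxaborolan-2-yl)-3-[(trimethylsilyl)methyl]but-3-en-1-yl]cyclohexane-1-carboxylate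
Conditions: CuCl (cat.), Xantphos (cat.), B2pin2, NaOt-Bu, THF, rt; then Me3SiCH2I
Reagents that add atoms: bis(pinacolato)diboron (CC1(C)OB(OC1(C)C)B1OC(C)(C)C(C)(C)O1); (iodomethyl)trimethylsilane (C[Si](C)(C)CI)
Why: Copper-catalysed formal carboboration of a terminal alkyne: the Cu–Bpin species adds syn with boron on the terminal carbon and the alkenylcopper is alkylated with retention, so that CH2SiMe3 and Bpin end up cis (Z).

Step 19
Reactants: 21 [5+2] adduct; 30 alkenylboronate
Product: 31 skipped diene (C9–C11 joined; C8=C9 Z, C12=C13 E; free enol), ring A methyl ester linked through C6–C7 to the allylsilane and through C11 to the north half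
Conditions: Pd(PPh3)4 (cat.), K3PO4, THF–H2O, 50 °C
Reagents that add atoms: none
Why: Suzuki–Miyaura allyl–alkenyl coupling: the primary allylic acetate gives a π-allyl–Pd complex, and transmetallation and reductive elimination at the unsubstituted terminus C11 form the 1,4-diene with retention of both alkene geometries (any O-allylation of the enolate is reversible under Pd).

Step 20
Reactants: 31 skipped diene
Product: 32 enol acetate of 31 (C11′–OAc)
Conditions: Ac2O, pyridine, DMAP (cat.), CH2Cl2, 0 °C
Reagents that add atoms: acetic anhydride (CC(=O)OC(C)=O)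
Why: O-Acylation of the acidic diosphenol hydroxyl under nucleophilic catalysis masks the enol against the electrophilic N–F oxidant of the next step.

Step 21
Reactants: 32 enol acetate
Product: 33 ring-B-closed trans-decalin with exocyclic C8=C17 methylene (methyl ester, enol acetate)
Conditions: Co(salen*) [N,N′-bis(3,5-di-tert-butylsalicylidene)cyclohexane-1,2-diaminato cobalt, divalent cobalt] (cat.), N-fluoro-2,4,6-trimethylpyridinium triflate, (Me2SiH)2O, CH2Cl2–HFIP, 0 °C
Reagents that add atoms: none
Why: Proposed new method: a cobalt hydride (from the catalyst, the N–F oxidant and the disiloxane) transfers a hydrogen atom to the only 1,1-disubstituted alkene C10=C20; the tertiary C10 radical is captured by cobalt and oxidised to a cation equivalent, C9 of the (Z)-allylsilane attacks it, and the β-silyl cation at C8 loses Me3Si+ to give the C8=C17 methylene regiospecifically (direct 6-endo radical addition followed by oxidation would converge on the same product). The closest known reaction types are the cobalt-catalysed hydrogen-atom-transfer radical–polar crossover hydroarylation and polyene cyclisation of 1,1-disubstituted alkenes and the classical allylsilane-terminated cation–olefin cyclisation; the allylsilane terminator under these conditions is the new element. Ring B closes by C9–C10 bond formation in a 6-endo-trig mode with respect to the C8=C9 π bond through a chair transition state. C10 (methyl axial, trans fusion) is controlled by the resident C5 centre, whose C6 chain stays equatorial, and C9 (side chain equatorial) by the Z geometry of the allylsilane. The step needs hydrogen-atom transfer to C10=C20 in the presence of three trisubstituted alkenes (secured by its 1,1-disubstitution) and carbon capture of C10 faster than loss of H5 or ester participation (secured by the nucleophilic allylsilane and the reversibly participating methyl ester). The aldehyde is spared because no Lewis acid is present.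

Step 22
Reactants: 33 protected cyclisation product
Product: 34 CNP0256710.1 (target)
Conditions: n-PrSLi, HMPA, rt; then aq. HCl (pH 3)
Reagents that add atoms: none
Why: SN2 dealkylation of the hindered methyl ester by thiolate at the methyl carbon and thiolysis of the enol acetate in the same operation; no stereocentre is touched.

**Compound list**

1 | 2-isopropylanisole | COc1ccccc1C(C)C | starting material
2 | 4-(chloromethyl)-1-methoxy-2-(propan-2-yl)benzene | COc1ccc(CCl)cc1C(C)C | intermediate
3 | geranyl chloride | ClC/C=C(\C)CCC=C(C)C | starting material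
4 | [4-methoxy-3-(propan-2-yl)benzyl]magnesium chloride | COc1ccc(C[Mg]Cl)cc1C(C)C | intermediate
5 | 4-[(3E)-4,8-dimethylnona-3,7-dien-1-yl]-1-methoxy-2-(propan-2-yl)benzene | COc1ccc(CC/C=C(\C)CCC=C(C)C)cc1C(C)C | intermediate
6 | (+)-ferruginol methyl ether (4bS,8aS) | COc1cc2c(cc1C(C)C)CC[C@H]1C(C)(C)CCC[C@]21C | intermediate
7 | sugiol methyl ether (7-ketone) | COc1cc2c(cc1C(C)C)C(=O)C[C@H]1C(C)(C)CCC[C@]21C | intermediate
8 | 6-trifluoroacetyl derivative of 7 | COc1cc2c(cc1C(C)C)C(=O)C(C(=O)C(F)(F)F)[C@H]1C(C)(C)CCC[C@]21C | intermediate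
9 | 6-diazo-12-methoxyabieta-8,11,13-trien-7-one | COc1cc2c(cc1C(C)C)C(=O)C(=[N+]=[N-])[C@H]1C(C)(C)CCC[C@]21C | intermediate
10 | ring-contracted aryl ketene | COc1cc2c(cc1C(C)C)C(=C=O)[C@H]1C(C)(C)CCC[C@]21C | intermediate
11 | ring-contracted methyl ester, C6′ epimer mixture | COc1cc2c(cc1C(C)C)C(C(=O)OC)[C@H]1C(C)(C)CCC[C@]21C | intermediate
12 | methyl (4aS,9R,9aS)-6-methoxy-1,1,4a-trimethyl-7-(propan-2-yl)-2,3,4,4a,9,9a-hexahydro-1H-fluorene-9-carboxylate | COc1cc2c(cc1C(C)C)[C@H](C(=O)OC)[C@H]1C(C)(C)CCC[C@]21C | intermediate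
13 | 6-hydroxy analogue of 12 (phenol ester) | Oc1cc2c(cc1C(C)C)[C@H](C(=O)OC)[C@H]1C(C)(C)CCC[C@]21C | intermediate
14 | (4aS,9R,9aS)-9-(hydroxymethyl)-1,1,4a-trimethyl-7-(propan-2-yl)-2,3,4,4a,9,9a-hexahydro-1H-fluoren-6-ol | Oc1cc2c(cc1C(C)C)[C@H](CO)[C@H]1C(C)(C)CCC[C@]21C | intermediate
15 | 11′,12′-o-quinone 9-carbaldehyde | O=C1C(=O)C2=C(C=C1C(C)C)[C@H](C=O)[C@H]1C(C)(C)CCC[C@]21C | intermediate
16 | 14′-(pentafluorophenylthio) o-quinone aldehyde | O=C1C(=O)C2=C(C(Sc3c(F)c(F)c(F)c(F)c3F)=C1C(C)C)[C@H](C=O)[C@H]1C(C)(C)CCC[C@]21C | intermediate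
17 | (4aS,9R,9aS)-6-hydroxy-1,1,4a-trimethyl-5,8-dioxo-7-(propan-2-yl)-2,3,4,4a,5,8,9,9a-octahydro-1H-fluorene-9-carbaldehyde | CC(C)C1=C(O)C(=O)C2=C(C1=O)[C@H](C=O)[C@H]1C(C)(C)CCC[C@]21C | intermediate
18 | (E)-3-methylpent-2-en-4-yn-1-ol | OC/C=C(\C)C#C | starting material
19 | (E)-3-methylpenta-2,4-dien-1-ol | OC/C=C(\C)C=C | intermediate
20 | (E)-3-methylpenta-2,4-dien-1-yl acetate | CC(=O)OC/C=C(\C)C=C | intermediate
21 | [5+2] adduct, allylic acetate, free enol | CC(=O)OC/C=C(\C)[C@@H]1C[C@@]23C(=O)[C@]1(C(C)C)C(=O)C(O)=C2[C@@]1(C)CCCC(C)(C)[C@@H]1[C@H]3C=O | intermediate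
22 | methyl 3-oxocyclohex-1-ene-1-carboxylate | COC(=O)C1=CC(=O)CCC1 | starting material
23 | methylzinc enolate of methyl (R)-1-methyl-3-oxocyclohexane-1-carboxylate | C[Zn]OC1=C[C@](C)(C(=O)OC)CCC1 | intermediate
24 | methyl (1R,2S)-1-methyl-3-oxo-2-(prop-2-en-1-yl)cyclohexane-1-carboxylate | O=C1CCC[C@@](C)(C(=O)OC)[C@@H]1CC=C | intermediate
25 | methyl (1R,2R)-1-methyl-3-methylidene-2-(prop-2-en-1-yl)cyclohexane-1-carboxylate | C=C1CCC[C@@](C)(C(=O)OC)[C@@H]1CC=C | intermediate
26 | B-alkyl disiamylborane from 25 | C=C1CCC[C@@](C)(C(=O)OC)[C@@H]1CCCB(C(C)C(C)C)C(C)C(C)C | intermediate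
27 | methyl (1R,2R)-2-(3-hydroxypropyl)-1-methyl-3-methylidenecyclohexane-1-carboxylate | C=C1CCC[C@@](C)(C(=O)OC)[C@@H]1CCCO | intermediate
28 | methyl (1R,2R)-1-methyl-3-methylidene-2-(3-oxopropyl)cyclohexane-1-carboxylate | C=C1CCC[C@@](C)(C(=O)OC)[C@@H]1CCC=O | intermediate
29 | methyl (1R,2R)-2-(but-3-yn-1-yl)-1-methyl-3-methylidenecyclohexane-1-carboxylate | C=C1CCC[C@@](C)(C(=O)OC)[C@@H]1CCC#C | intermediate
30 | (Z)-alkenyl pinacolboronate with CH2SiMe3 on C8 | C=C1CCC[C@@](C)(C(=O)OC)[C@@H]1CC/C(C[Si](C)(C)C)=C/B1OC(C)(C)C(C)(C)O1 | intermediate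
31 | skipped diene, free enol | C=C1CCC[C@@](C)(C(=O)OC)[C@@H]1CC/C(C[Si](C)(C)C)=C/C/C=C(\C)[C@@H]1C[C@@]23C(=O)[C@]1(C(C)C)C(=O)C(O)=C2[C@@]1(C)CCCC(C)(C)[C@@H]1[C@H]3C=O | intermediate
32 | enol acetate of 31 | C=C1CCC[C@@](C)(C(=O)OC)[C@@H]1CC/C(C[Si](C)(C)C)=C/C/C=C(\C)[C@@H]1C[C@@]23C(=O)[C@]1(C(C)C)C(=O)C(OC(C)=O)=C2[C@@]1(C)CCCC(C)(C)[C@@H]1[C@H]3C=O | intermediate
33 | methyl ester, enol acetate of the target | C=C1CC[C@@H]2[C@](C)(CCC[C@@]2(C)C(=O)OC)[C@H]1C/C=C(\C)[C@@H]1C[C@@]23C(=O)[C@]1(C(C)C)C(=O)C(OC(C)=O)=C2[C@@]1(C)CCCC(C)(C)[C@@H]1[C@H]3C=O | intermediate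
34 | CNP0256710.1 | C=C1CC[C@@H]2[C@](C)(CCC[C@@]2(C)C(=O)O)[C@H]1C/C=C(\C)[C@@H]1C[C@@]23C(=O)[C@]1(C(C)C)C(=O)C(O)=C2[C@@]1(C)CCCC(C)(C)[C@@H]1[C@H]3C=O | target

Total step count: 22. Longest linear sequence: 14 steps (steps 1–9, 12, 19–22).

**Steps most likely to fail**

Step 21. The cation equivalent at C10 may lose H5 (giving the tetrasubstituted C5=C10 alkene) or be reduced before it is captured, and the N–F oxidant may fluorodesilylate the allylsilane. The fallback uses known chemistry and sets out from 32. Mukaiyama hydration (Mn(dpm)3, PhSiH3, O2, i-PrOH, 0 °C) at the 1,1-disubstituted alkene gives the tertiary C10 alcohol F1. Ionisation of F1 with SnCl4 in dilute CH2Cl2 at −78 °C then triggers the classical allylsilane-terminated cation–olefin cyclisation through the same chair transition state and returns to 33.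

Step 12. Ordinary [4+2] addition of the diene across a quinone C=C bond, attack on the β face or with the wrong diene terminus, and Lewis-acid ionisation of the allylic acetate may all compete. The fallback sets out from 17, which is reduced with Na2S2O4 (EtOAc–H2O) to the 5,6,8-trihydroxy-arene (hydroquinone) F2. Constant-current anodic oxidation of F2 (graphite anode, LiClO4, HFIP–CH2Cl2, 0 °C) in the presence of 20 generates the O-protonated quinone, that is the oxidopentadienyl cation, directly in an ionising medium and without Lewis acid. This is the manifold of the known anodic phenol–olefin [5+2] cycloadditions, and it returns to 21.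

Step 18. Alkylation of the β-borylalkenylcopper by the α-silyl iodide may be slow, so that protonation of the copper intermediate wins and the CH2SiMe3 group is not installed. The fallback sets out from 29. Carbocupration with the (trimethylsilyl)methylcopper reagent made from Me3SiCH2MgCl and CuBr·SMe2 (Et2O–Me2S, −40 → −10 °C) adds syn across the alkyne, and an iodine quench gives the (Z)-alkenyl iodide F3. Miyaura borylation of F3 (PdCl2(dppf), B2pin2, KOPh, toluene, 50 °C) proceeds with retention and returns to 30.

**Further compounds**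

F1 | step 21 | C10 tertiary alcohol from hydration of 32 (C10 epimers) | CC1(O)CCC[C@@](C)(C(=O)OC)[C@@H]1CC/C(C[Si](C)(C)C)=C/C/C=C(\C)[C@@H]1C[C@@]23C(=O)[C@]1(C(C)C)C(=O)C(OC(C)=O)=C2[C@@]1(C)CCCC(C)(C)[C@@H]1[C@H]3C=O
F2 | step 12 | (4aS,9R,9aS)-5,6,8-trihydroxy-1,1,4a-trimethyl-7-(propan-2-yl)-2,3,4,4a,9,9a-hexahydro-1H-fluorene-9-carbaldehyde | CC(C)c1c(O)c(O)c2c(c1O)[C@H](C=O)[C@H]1C(C)(C)CCC[C@]21C
F3 | step 18 | methyl (1R,2R)-2-[(3Z)-4-iodo-3-[(trimethylsilyl)methyl]but-3-en-1-yl]-1-methyl-3-methylidenecyclohexane-1-carboxylate | C=C1CCC[C@@](C)(C(=O)OC)[C@@H]1CC/C(C[Si](C)(C)C)=C/I
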